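The tetrahydrofuran ring (O1, C2 aryl, C3 CH2OH, C4 aroyl, C5) is traced back to a cis-γ-aryl-β-(silyloxymethyl)-α-methylene-γ-butyrolactone whose carbonyl carbon is C5 and whose exocyclic CH2 is the later ketone carbon on C4. One operation, addition of a 2-methoxycarbonyl allylboronate to 3,4,5-trimethoxybenzaldehyde under chiral phosphoric acid catalysis followed by closure of the boron alkoxide onto the ester, forms the C2–C3 bond with both stereocentres (2,3-cis) and the O1–C5 bond, closing the ring. The precursor is a geometrically pure (E)-allylboronate with CH2OTBS cis to CH2Bpin, made from a Morita–Baylis–Hillman acetate. C4 is set later under thermodynamic control.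

Key step: step 4

Numbering: atom labels C2–C5 in the text follow O1, C2 (aryl), C3 (CH2OH), C4 (aroyl), C5; locants inside compound names follow nomenclature rules.

Assumption: the sense of induction is taken from simple allyl and crotyl pinacolboronates, where the (R)-configured binaphthyl phosphoric acid directs addition to the Re face of aryl aldehydes; the (S)-acid is therefore specified for the Si-face addition needed here, and its mirror image would be used if the ester-bearing reagent responded in the opposite sense.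

Step 1
Reactants: 1 methyl acrylate; 2 (tert-butyldimethylsilyloxy)acetaldehyde
Product: 3 methyl 4-[(tert-butyldimethylsilyl)oxy]-3-hydroxy-2-methylenebutanoate (racemic)
Conditions: 1,4-diazabicyclo[2.2.2]octane (DABCO, 0.5 equiv), excess 1, MeOH (cat.), rt
Reagents that add atoms: none
Why: Morita–Baylis–Hillman reaction, in which the amine adds to the acrylate and the zwitterionic enolate attacks the reactive α-silyloxy aldehyde; the carbinol centre is racemic and is erased in step 3.

Step 2
Reactants: 3 methyl 4-[(tert-butyldimethylsilyl)oxy]-3-hydroxy-2-methylenebutanoate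
Product: 4 methyl 3-acetoxy-4-[(tert-butyldimethylsilyl)oxy]-2-methylenebutanoate (racemic)
Conditions: Ac2O, pyridine, 4-(dimethylamino)pyridine (cat.), CH2Cl2, 0 °C
Reagents that add atoms: acetic anhydride, CC(=O)OC(C)=O
Why: Standard O-acetylation of a secondary allylic alcohol, kept cold and short so that the acetate does not undergo amine-induced allylic transposition.

Step 3
Reactants: 4 methyl 3-acetoxy-4-[(tert-butyldimethylsilyl)oxy]-2-methylenebutanoate
Product: 5 methyl (E)-4-[(tert-butyldimethylsilyl)oxy]-2-[(4,4,5,5-tetramethyl-1,3,2-dioxaborolan-2-yl)methyl]but-2-enoate (CH2OTBS cis to CH2Bpin, trans to the ester)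
Conditions: B2pin2 (1.1 equiv), CuCl (10 mol %), LiCl, KOAc, DMF, rt; chromatography to geometric purity
Reagents that add atoms: bis(pinacolato)diboron, CC1(C)OB(OC1(C)C)B1OC(C)(C)C(C)(C)O1
Why: Copper-catalysed SN2′ borylation of a Morita–Baylis–Hillman acetate, in which the boryl copper species adds to the acrylate terminus and acetate leaves from the ester enolate, the trisubstituted alkene forming with the substituent trans to the ester as is usual for ester-derived SN2′ products.

Step 4
Reactants: 6 3,4,5-trimethoxybenzaldehyde; 5 methyl (E)-4-[(tert-butyldimethylsilyl)oxy]-2-[(4,4,5,5-tetramethyl-1,3,2-dioxaborolan-2-yl)methyl]but-2-enoate (1.2 equiv)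
Product: 8 (4S,5S)-4-{[(tert-butyldimethylsilyl)oxy]methyl}-3-methylene-5-(3,4,5-trimethoxyphenyl)dihydrofuran-2(3H)-one (cis lactone), via syn O-pinacolboryl homoallylic ester 7 (not isolated)
Conditions: (S)-3,3′-bis(2,4,6-triisopropylphenyl)-1,1′-binaphthyl-2,2′-diyl hydrogen phosphate [(S)-TRIP, 10 mol %], PhMe, −20 °C → rt; then pyridinium p-toluenesulfonate (cat.), 40 °C
Reagents that add atoms: none
Why: The phosphoric acid hydrogen-bonds to a pinacol oxygen of 5 while its P=O oxygen engages the formyl hydrogen of 6, and the C2–C3 bond forms through a closed six-membered Zimmerman–Traxler chair, the closest known reaction types being the chiral phosphoric acid-catalysed allyl- and crotylboration of aryl aldehydes with pinacol boronates and the Brønsted acid-promoted allylboration–lactonisation of 2-alkoxycarbonyl allylboronates. In the chair the aryl group of 6 is equatorial and CH2OTBS, being cis to CH2Bpin on the alkene, is axial, so the syn borate 7 results and the C3 configuration relative to C2 (cis in the ring) is dictated by the alkene geometry of 5. The absolute configuration at C2 is set by the catalyst, the (S)-acid being chosen to open the Si face of the aldehyde. The boron-bound oxygen of 7 then adds to the adjacent ester carbonyl in a 5-exo-trig acyl substitution that expels MeO–Bpin and forms the O1–C5 bond, the C2–O1 bond staying intact. The step needs syn diastereoselectivity, which the geometric purity of 5 and the closed transition state secure, and aldehyde-face selectivity, which rests on the catalyst and is helped by the slow uncatalysed reaction of this ester-deactivated boronate at low temperature. Only a weak acid (pyridinium p-toluenesulfonate) is used to complete ring closure, so that the electron-rich benzylic C–O bond is not ionised and the cis relationship survives.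

Step 5
Reactants: 8 (4S,5S)-4-{[(tert-butyldimethylsilyl)oxy]methyl}-3-methylene-5-(3,4,5-trimethoxyphenyl)dihydrofuran-2(3H)-one
Product: 9 (1S,2S)-2-{[(tert-butyldimethylsilyl)oxy]methyl}-3-methylene-1-(3,4,5-trimethoxyphenyl)butane-1,4-diol
Conditions: i-Bu2AlH (4 equiv), CH2Cl2, −78 → 0 °C; aqueous KNaC4H4O6 work-up
Reagents that add atoms: none
Why: Hydride reduction of an α-methylene lactone by 1,2-addition through the lactol to the 2-methylene-1,4-diol, which leaves the alkene, the silyl ether and both stereocentres untouched.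

Step 6
Reactants: 9 (1S,2S)-2-{[(tert-butyldimethylsilyl)oxy]methyl}-3-methylene-1-(3,4,5-trimethoxyphenyl)butane-1,4-diol
Product: 11 tert-butyldimethyl{[(2S,3S)-4-methylene-2-(3,4,5-trimethoxyphenyl)tetrahydrofuran-3-yl]methoxy}silane, via primary allylic tosylate 10 (not isolated)
Conditions: Ts2O (1.1 equiv), Et3N, 4-(dimethylamino)pyridine (cat.), CH2Cl2, −20 °C → rt
Reagents that add atoms: none
Why: Williamson-type cycloetherification, in which the unhindered primary allylic hydroxyl is sulfonylated selectively and the benzylic hydroxyl displaces the tosylate (5-exo-tet, the SN2′ mode giving the same product because the 2-substituted allyl unit is symmetrical), so the C2–O1 bond is never broken and C2 and C3 keep their configuration.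

Step 7
Reactants: 11 tert-butyldimethyl{[(2S,3S)-4-methylene-2-(3,4,5-trimethoxyphenyl)tetrahydrofuran-3-yl]methoxy}silane
Product: 13 [(3R,4S,5S)-4-{[(tert-butyldimethylsilyl)oxy]methyl}-5-(3,4,5-trimethoxyphenyl)tetrahydrofuran-3-yl]methanol (all-cis, expected major C4 epimer), via B-alkyl-9-BBN adduct 12 (not isolated)
Conditions: 9-borabicyclo[3.3.1]nonane (9-BBN, 1.5 equiv), THF, 0 °C → rt; then NaOH, H2O2, H2O, 0 °C → rt
Reagents that add atoms: hydrogen peroxide, OO
Why: Hydroboration–oxidation puts boron on the terminal carbon of the 1,1-disubstituted alkene and the borane should add anti to the cis aryl and silyloxymethyl groups to give mainly the all-cis C4 epimer, which is immaterial because C4 is equilibrated in step 10.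

Step 8
Reactants: 13 [(3R,4S,5S)-4-{[(tert-butyldimethylsilyl)oxy]methyl}-5-(3,4,5-trimethoxyphenyl)tetrahydrofuran-3-yl]methanol
Product: 14 (3S,4S,5S)-4-{[(tert-butyldimethylsilyl)oxy]methyl}-5-(3,4,5-trimethoxyphenyl)tetrahydrofuran-3-carbaldehyde
Conditions: Dess–Martin periodinane, CH2Cl2, 0 °C → rt
Reagents that add atoms: none
Why: Dess–Martin oxidation of a primary alcohol to the aldehyde under near-neutral conditions that spare the silyl ether and the benzylic ether.

Step 9
Reactants: 14 (3S,4S,5S)-4-{[(tert-butyldimethylsilyl)oxy]methyl}-5-(3,4,5-trimethoxyphenyl)tetrahydrofuran-3-carbaldehyde; 15 5-bromo-1,2,3-trimethoxybenzene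
Product: 17 [(3S,4S,5S)-4-{[(tert-butyldimethylsilyl)oxy]methyl}-5-(3,4,5-trimethoxyphenyl)tetrahydrofuran-3-yl](3,4,5-trimethoxyphenyl)methanol (carbinol epimers), via (3,4,5-trimethoxyphenyl)magnesium bromide 16 (not isolated)
Conditions: 15, Mg, THF, rt; then 14, THF, −78 → 0 °C; aqueous NH4Cl
Reagents that add atoms: none
Why: Grignard addition of an aryl magnesium bromide to an aldehyde, the new carbinol centre forming as a mixture that the next oxidation removes.

Step 10
Reactants: 17 [(3S,4S,5S)-4-{[(tert-butyldimethylsilyl)oxy]methyl}-5-(3,4,5-trimethoxyphenyl)tetrahydrofuran-3-yl](3,4,5-trimethoxyphenyl)methanol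
Product: 19 [(3R,4S,5S)-4-{[(tert-butyldimethylsilyl)oxy]methyl}-5-(3,4,5-trimethoxyphenyl)tetrahydrofuran-3-yl](3,4,5-trimethoxyphenyl)methanone (3,4-trans), via all-cis ketone 18 (not isolated)
Conditions: Dess–Martin periodinane, CH2Cl2, rt; then K2CO3, MeOH/THF, rt
Reagents that add atoms: none
Why: Dess–Martin oxidation gives the aryl ketone and base-mediated enolisation then equilibrates C4 to the favoured 3,4-trans isomer (relief of the contiguous all-cis arrangement, both C4 epimers from step 7 converging), β-elimination of O1 being stereoelectronically disfavoured because the C5–O1 bond lies orthogonal to the enolate π system.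

Step 11
Reactants: 19 [(3R,4S,5S)-4-{[(tert-butyldimethylsilyl)oxy]methyl}-5-(3,4,5-trimethoxyphenyl)tetrahydrofuran-3-yl](3,4,5-trimethoxyphenyl)methanone
Product: 20 [(3R,4S,5S)-4-(hydroxymethyl)-5-(3,4,5-trimethoxyphenyl)tetrahydrofuran-3-yl](3,4,5-trimethoxyphenyl)methanone (target)
Conditions: HF·pyridine, pyridine, THF, 0 °C → rt
Reagents that add atoms: none
Why: Fluoride cleavage of a primary silyl ether under buffered, non-basic conditions, so that the enolisable C4 centre is not re-equilibrated towards a cis isomer that could be trapped as a bicyclic hemiketal.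

Compound list
1 | methyl acrylate | C=CC(=O)OC | starting material
2 | (tert-butyldimethylsilyloxy)acetaldehyde | CC(C)(C)[Si](C)(C)OCC=O | starting material
3 | methyl 4-[(tert-butyldimethylsilyl)oxy]-3-hydroxy-2-methylenebutanoate (racemic) | COC(=O)C(=C)C(O)CO[Si](C)(C)C(C)(C)C | intermediate
4 | methyl 3-acetoxy-4-[(tert-butyldimethylsilyl)oxy]-2-methylenebutanoate (racemic) | COC(=O)C(=C)C(OC(C)=O)CO[Si](C)(C)C(C)(C)C | intermediate
5 | methyl (E)-4-[(tert-butyldimethylsilyl)oxy]-2-[(4,4,5,5-tetramethyl-1,3,2-dioxaborolan-2-yl)methyl]but-2-enoate | COC(=O)/C(CB1OC(C)(C)C(C)(C)O1)=C/CO[Si](C)(C)C(C)(C)C | intermediate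
6 | 3,4,5-trimethoxybenzaldehyde | COc1cc(C=O)cc(OC)c1OC | starting material
7 | methyl (S)-4-[(tert-butyldimethylsilyl)oxy]-2-methylene-3-{(S)-[(4,4,5,5-tetramethyl-1,3,2-dioxaborolan-2-yl)oxy](3,4,5-trimethoxyphenyl)methyl}butanoate (syn borate, not isolated) | CC1(C)OB(O[C@H](c2cc(OC)c(OC)c(OC)c2)[C@H](CO[Si](C)(C)C(C)(C)C)C(=C)C(=O)OC)OC1(C)C | intermediate
8 | (4S,5S)-4-{[(tert-butyldimethylsilyl)oxy]methyl}-3-methylene-5-(3,4,5-trimethoxyphenyl)dihydrofuran-2(3H)-one | C=C1C(=O)O[C@H](c2cc(OC)c(OC)c(OC)c2)[C@@H]1CO[Si](C)(C)C(C)(C)C | intermediate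
9 | (1S,2S)-2-{[(tert-butyldimethylsilyl)oxy]methyl}-3-methylene-1-(3,4,5-trimethoxyphenyl)butane-1,4-diol | O[C@H](c1cc(OC)c(OC)c(OC)c1)[C@H](CO[Si](C)(C)C(C)(C)C)C(=C)CO | intermediate
10 | (3S,4S)-3-{[(tert-butyldimethylsilyl)oxy]methyl}-4-hydroxy-2-methylene-4-(3,4,5-trimethoxyphenyl)butyl 4-methylbenzenesulfonate (not isolated) | O[C@H](c1cc(OC)c(OC)c(OC)c1)[C@H](CO[Si](C)(C)C(C)(C)C)C(=C)COS(=O)(=O)c1ccc(C)cc1 | intermediate
11 | tert-butyldimethyl{[(2S,3S)-4-methylene-2-(3,4,5-trimethoxyphenyl)tetrahydrofuran-3-yl]methoxy}silane | C=C1CO[C@H](c2cc(OC)c(OC)c(OC)c2)[C@@H]1CO[Si](C)(C)C(C)(C)C | intermediate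
12 | 9-{[(3S,4S,5S)-4-{[(tert-butyldimethylsilyl)oxy]methyl}-5-(3,4,5-trimethoxyphenyl)tetrahydrofuran-3-yl]methyl}-9-borabicyclo[3.3.1]nonane (all-cis, not isolated) | B1(C[C@@H]2CO[C@H](c3cc(OC)c(OC)c(OC)c3)[C@@H]2CO[Si](C)(C)C(C)(C)C)C4CCCC1CCC4 | intermediate
13 | [(3R,4S,5S)-4-{[(tert-butyldimethylsilyl)oxy]methyl}-5-(3,4,5-trimethoxyphenyl)tetrahydrofuran-3-yl]methanol (all-cis) | OC[C@@H]1CO[C@H](c2cc(OC)c(OC)c(OC)c2)[C@@H]1CO[Si](C)(C)C(C)(C)C | intermediate
14 | (3S,4S,5S)-4-{[(tert-butyldimethylsilyl)oxy]methyl}-5-(3,4,5-trimethoxyphenyl)tetrahydrofuran-3-carbaldehyde (all-cis) | O=C[C@@H]1CO[C@H](c2cc(OC)c(OC)c(OC)c2)[C@@H]1CO[Si](C)(C)C(C)(C)C | intermediate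
15 | 5-bromo-1,2,3-trimethoxybenzene | COc1cc(Br)cc(OC)c1OC | starting material
16 | (3,4,5-trimethoxyphenyl)magnesium bromide (not isolated) | COc1cc([Mg]Br)cc(OC)c1OC | intermediate
17 | [(3S,4S,5S)-4-{[(tert-butyldimethylsilyl)oxy]methyl}-5-(3,4,5-trimethoxyphenyl)tetrahydrofuran-3-yl](3,4,5-trimethoxyphenyl)methanol (all-cis ring, carbinol epimers) | OC(c1cc(OC)c(OC)c(OC)c1)[C@@H]1CO[C@H](c2cc(OC)c(OC)c(OC)c2)[C@@H]1CO[Si](C)(C)C(C)(C)C | intermediate
18 | [(3S,4S,5S)-4-{[(tert-butyldimethylsilyl)oxy]methyl}-5-(3,4,5-trimethoxyphenyl)tetrahydrofuran-3-yl](3,4,5-trimethoxyphenyl)methanone (all-cis, not isolated) | O=C(c1cc(OC)c(OC)c(OC)c1)[C@@H]1CO[C@H](c2cc(OC)c(OC)c(OC)c2)[C@@H]1CO[Si](C)(C)C(C)(C)C | intermediate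
19 | [(3R,4S,5S)-4-{[(tert-butyldimethylsilyl)oxy]methyl}-5-(3,4,5-trimethoxyphenyl)tetrahydrofuran-3-yl](3,4,5-trimethoxyphenyl)methanone (3,4-trans) | O=C(c1cc(OC)c(OC)c(OC)c1)[C@H]1CO[C@H](c2cc(OC)c(OC)c(OC)c2)[C@@H]1CO[Si](C)(C)C(C)(C)C | intermediate
20 | [(3R,4S,5S)-4-(hydroxymethyl)-5-(3,4,5-trimethoxyphenyl)tetrahydrofuran-3-yl](3,4,5-trimethoxyphenyl)methanone | COc1cc(C(=O)[C@H]2CO[C@H](c3cc(OC)c(OC)c(OC)c3)[C@@H]2CO)cc(OC)c1OC | target

Total step count: 11. Longest linear sequence: 11 steps (from 1 and 2 to 20); 6 and 15 are commercial and enter in steps 4 and 9.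

Steps most likely to fail

Step 4. The weak chiral acid may turn over the ester-deactivated boronate too slowly, giving low conversion or poor facial selectivity. The cis relationship may also erode if the benzylic carbon ionises during ring closure. The fallback replaces catalyst control by covalent resolution. Setting out from 5 and 6, the uncatalysed addition (PhMe, rt to 40 °C) should give the syn adduct as a racemate through the same chair, that is borate 7 together with its mirror image, the (R,R)-borate F1. Hydrolytic work-up should give the (S,S)-hydroxy ester F2 and the (R,R)-hydroxy ester F3. Esterification of the mixture with (S)-2-methoxy-2-phenylacetic acid (N,N′-dicyclohexylcarbodiimide, 4-(dimethylamino)pyridine cat., CH2Cl2, 0 °C) should give the diastereomeric esters, the (1S,2S)-mandelate F4 from F2 and the (1R,2R)-mandelate F5 from F3, to be separated by chromatography or crystallisation. Excess i-Bu2AlH on F4 cleaves the mandelate and reduces the methyl ester in one operation and should deliver diol 9, where the route is rejoined.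

Step 10. Equilibration at C4 may stay incomplete on the hindered ketone, or the base may open the ring by loss of O1 from the enolate or remove the silyl group. The fallback inverts C4 one stage earlier, where the α-hydrogen is more acidic and an enamine pathway needs no strong base. Setting out from aldehyde 14, pyrrolidine (20 mol %) and AcOH in CH2Cl2 at rt should equilibrate it to the 3,4-trans aldehyde F6. Addition of Grignard reagent 16 (THF, −78 → 0 °C) should give the 3,4-trans carbinols F7, and Dess–Martin oxidation then returns to the route at ketone 19 without a base step.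

Step 6. Sulfonylation may also take place at the secondary benzylic hydroxyl, or the benzylic carbon may ionise, either of which would cost the C2 configuration; the reactive allylic sulfonate may also oligomerise. The fallback closes the ring through a π-allyl palladium intermediate, in which only the allylic C–O bond can be activated. Setting out from diol 9, methyl chloroformate and pyridine (CH2Cl2, −20 °C) should acylate the primary hydroxyl selectively to give the allylic methyl carbonate F8. Pd(PPh3)4 (5 mol %, zerovalent palladium) in THF at rt should ionise it with loss of CO2 and methoxide. The benzylic alkoxide then attacks either terminus of the symmetrical 2-substituted allyl unit and gives tetrahydrofuran 11, where the route is rejoined.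

Further compounds
F1 | step 4 | methyl (R)-4-[(tert-butyldimethylsilyl)oxy]-2-methylene-3-{(R)-[(4,4,5,5-tetramethyl-1,3,2-dioxaborolan-2-yl)oxy](3,4,5-trimethoxyphenyl)methyl}butanoate | CC1(C)OB(O[C@@H](c2cc(OC)c(OC)c(OC)c2)[C@@H](CO[Si](C)(C)C(C)(C)C)C(=C)C(=O)OC)OC1(C)C
F2 | step 4 | methyl (S)-4-[(tert-butyldimethylsilyl)oxy]-3-[(S)-hydroxy(3,4,5-trimethoxyphenyl)methyl]-2-methylenebutanoate | O[C@H](c1cc(OC)c(OC)c(OC)c1)[C@H](CO[Si](C)(C)C(C)(C)C)C(=C)C(=O)OC
F3 | step 4 | methyl (R)-4-[(tert-butyldimethylsilyl)oxy]-3-[(R)-hydroxy(3,4,5-trimethoxyphenyl)methyl]-2-methylenebutanoate | O[C@@H](c1cc(OC)c(OC)c(OC)c1)[C@@H](CO[Si](C)(C)C(C)(C)C)C(=C)C(=O)OC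
F4 | step 4 | (1S,2S)-2-{[(tert-butyldimethylsilyl)oxy]methyl}-3-(methoxycarbonyl)-1-(3,4,5-trimethoxyphenyl)but-3-en-1-yl (S)-2-methoxy-2-phenylacetate | CO[C@H](C(=O)O[C@H](c1cc(OC)c(OC)c(OC)c1)[C@H](CO[Si](C)(C)C(C)(C)C)C(=C)C(=O)OC)c1ccccc1
F5 | step 4 | (1R,2R)-2-{[(tert-butyldimethylsilyl)oxy]methyl}-3-(methoxycarbonyl)-1-(3,4,5-trimethoxyphenyl)but-3-en-1-yl (S)-2-methoxy-2-phenylacetate | CO[C@H](C(=O)O[C@@H](c1cc(OC)c(OC)c(OC)c1)[C@@H](CO[Si](C)(C)C(C)(C)C)C(=C)C(=O)OC)c1ccccc1
F6 | step 10 | (3R,4S,5S)-4-{[(tert-butyldimethylsilyl)oxy]methyl}-5-(3,4,5-trimethoxyphenyl)tetrahydrofuran-3-carbaldehyde (3,4-trans) | O=C[C@H]1CO[C@H](c2cc(OC)c(OC)c(OC)c2)[C@@H]1CO[Si](C)(C)C(C)(C)C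
F7 | step 10 | [(3R,4S,5S)-4-{[(tert-butyldimethylsilyl)oxy]methyl}-5-(3,4,5-trimethoxyphenyl)tetrahydrofuran-3-yl](3,4,5-trimethoxyphenyl)methanol (3,4-trans, carbinol epimers) | OC(c1cc(OC)c(OC)c(OC)c1)[C@H]1CO[C@H](c2cc(OC)c(OC)c(OC)c2)[C@@H]1CO[Si](C)(C)C(C)(C)C
F8 | step 6 | (3S,4S)-3-{[(tert-butyldimethylsilyl)oxy]methyl}-4-hydroxy-2-methylene-4-(3,4,5-trimethoxyphenyl)butyl methyl carbonate | O[C@H](c1cc(OC)c(OC)c(OC)c1)[C@H](CO[Si](C)(C)C(C)(C)C)C(=C)COC(=O)OC
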